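**Retrosynthetic overview**
1. Dielsianone is unveiled by chelation-controlled cleavage of the C5 methyl ether of its 5-O-methyl ether. The 1,2-dione comes from Riley oxidation of a deoxybenzoin, itself made by palladium-catalysed α-arylation of 4'-methoxyacetophenone with 6-bromo-5,8-dimethoxy-2,2-dimethyl-2H-chromene.
2. The pyran ring is the only ring made in the route (both benzene rings are bought). It is closed at C2–C3 by a platinum-catalysed hydride-shift cycloisomerisation of 1-bromo-3-ethynyl-2,5-dimethoxy-4-isopropoxybenzene: the isopropyl methine becomes C2 with its two methyl groups, and the ethynyl group becomes C4=C3.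
3. Enabling feature: C2 carries the ring oxygen O1 and two methyl groups, and C3 is an unsubstituted CH. The opened pyran ring is therefore an aryl isopropyl ether ortho to a terminal alkyne, with a tertiary, oxygen-activated C–H bond five atoms (H–C2–O1–C8a–C4a–C4) from the arene-bound alkyne carbon.
4. The alkyne is assembled from 2,5-dimethoxyphenol by ortho-formylation, para-bromination, O-isopropylation and Ohira–Bestmann homologation.

Key step: step 5

Remark: the target has no stereocentre, and the cis geometry of the C3=C4 bond is enforced by the six-membered ring, so no stereodescriptor is needed in any SMILES.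

**Step 1**
Reactants: 1 2,5-dimethoxyphenol
Product: 3 2-hydroxy-3,6-dimethoxybenzaldehyde, via 2-(hydroxymethyl)-3,6-dimethoxyphenol 2 (not isolated)
Conditions: MgCl2 (2 equiv), Et3N (4 equiv), (CH2O)n (6 equiv), MeCN, reflux; then 1 M HCl
Reagents that add atoms: paraformaldehyde (as formaldehyde), C=O
Why: Casnati–Skattebøl ortho-formylation, in which the magnesium phenoxide delivers formaldehyde to the only free ortho position to give the hydroxymethyl phenol 2, which a second equivalent of formaldehyde oxidises to the salicylaldehyde by Oppenauer-type hydride transfer.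

**Step 2**
Reactants: 3 2-hydroxy-3,6-dimethoxybenzaldehyde
Product: 4 5-bromo-2-hydroxy-3,6-dimethoxybenzaldehyde
Conditions: NBS (1.05 equiv), MeCN, 0 °C to rt
Reagents that add atoms: N-bromosuccinimide, O=C1CCC(=O)N1Br
Why: Electrophilic aromatic bromination should occur at the position para to the phenol OH and ortho to a methoxy group, the only site activated by two oxygen donors and meta to the deactivating aldehyde.

**Step 3**
Reactants: 4 5-bromo-2-hydroxy-3,6-dimethoxybenzaldehyde
Product: 5 5-bromo-3,6-dimethoxy-2-(propan-2-yloxy)benzaldehyde
Conditions: 2-bromopropane (3 equiv), K2CO3, DMF, 60 °C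
Reagents that add atoms: 2-bromopropane, CC(C)Br
Why: Williamson ether synthesis (SN2 of the phenoxide on the secondary bromide, used in excess to offset E2) installs the isopropyl group whose methine carbon is to become C2 of the pyran ring.

**Step 4**
Reactants: 5 5-bromo-3,6-dimethoxy-2-(propan-2-yloxy)benzaldehyde
Product: 6 1-bromo-3-ethynyl-2,5-dimethoxy-4-(propan-2-yloxy)benzene
Conditions: dimethyl (1-diazo-2-oxopropyl)phosphonate (1.5 equiv), K2CO3 (3 equiv), MeOH/THF, 0 °C to rt
Reagents that add atoms: dimethyl (1-diazo-2-oxopropyl)phosphonate (Ohira–Bestmann reagent), COP(=O)(OC)C(=[N+]=[N-])C(C)=O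
Why: Seyferth–Gilbert homologation in the Ohira–Bestmann variant, in which methoxide deacylates the reagent, the diazomethylphosphonate anion olefinates the aldehyde and the diazoalkene loses N2 with 1,2-hydrogen shift to the terminal alkyne, under conditions mild enough for the aryl bromide.

**Step 5**
Reactants: 6 1-bromo-3-ethynyl-2,5-dimethoxy-4-(propan-2-yloxy)benzene
Product: 7 6-bromo-5,8-dimethoxy-2,2-dimethyl-2H-chromene
Conditions: PtCl2 (10 mol %), toluene, 4 Å MS, 90 °C
Reagents that add atoms: none
Why: Proposed new method: PtCl2 activates the terminal alkyne as a π-complex, whose arene-bound carbon (the future C4) takes up the methine hydride of the ortho isopropoxy group through a six-membered 1,5-transfer, and the aryl oxocarbenium ion so formed (ArO+=CMe2) is captured at its carbon by the alkenyl–platinum terminus (the future C3), which forms the C2–C3 bond and releases the catalyst; a vinylidene pathway with hydride delivery to the metal-bound carbon would converge on the same product. The closest known reaction type is the hydride-shift/cyclisation (hydroalkylation) of alkynes with ether or benzylic C–H bonds under PtI4, PtCl2 or R3PAuNTf2 catalysis, which turns alkynyl ethers into ring-fused cyclohexenes and 1-alkyl-2-ethynylbenzenes into indenes; what is new is an aryl isopropyl ether as the hydride donor and a 2H-chromene as the product. The pyran ring closes in a 6-endo sense at the former alkyne terminus, by attack of the alkenyl–metal carbon on the oxocarbenium carbon. No stereocentre is created, and the cis ring alkene follows from anti delivery of hydride and metal across the alkyne with retention at the metal-bearing carbon. The step needs hydride transfer to outrun 5-endo attack of the two flanking ether oxygens on the activated alkyne, and needs the isopropyl methine, not a methoxy C–H, to be the donor. The substrate secures this because methyl and isopropyl are poor migrating groups, so that oxygen attack is unproductive and reversible, because only the isopropyl group offers a tertiary α-oxy C–H bond, and because its two ortho neighbours twist the isopropoxy group out of the ring plane, which frees the oxygen lone pair for the oxocarbenium ion and holds the C–H bond over the alkyne five atoms away.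

**Step 6**
Reactants: 7 6-bromo-5,8-dimethoxy-2,2-dimethyl-2H-chromene; 8 1-(4-methoxyphenyl)ethan-1-one (4'-methoxyacetophenone)
Product: 9 2-(5,8-dimethoxy-2,2-dimethyl-2H-chromen-6-yl)-1-(4-methoxyphenyl)ethan-1-one
Conditions: 8 (1.5 equiv), Pd(OAc)2 (2 mol %), XPhos (4 mol %), NaOtBu (2.2 equiv), toluene, 80 °C
Reagents that add atoms: none
Why: Palladium-catalysed ketone α-arylation (Buchwald–Hartwig type), in which oxidative addition of the aryl bromide to zerovalent palladium, transmetalation with the sodium enolate of 8 and reductive elimination should give the deoxybenzoin, the ortho methoxy group disfavouring a second arylation, and the orientation of the ketone being immaterial because both bridge carbons become carbonyl groups.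

**Step 7**
Reactants: 9 2-(5,8-dimethoxy-2,2-dimethyl-2H-chromen-6-yl)-1-(4-methoxyphenyl)ethan-1-one
Product: 10 1-(5,8-dimethoxy-2,2-dimethyl-2H-chromen-6-yl)-2-(4-methoxyphenyl)ethane-1,2-dione
Conditions: SeO2 (2 equiv), 1,4-dioxane/H2O (20:1), 90 °C
Reagents that add atoms: selenium dioxide, O=[Se]=O
Why: Riley oxidation should convert the methylene that is both benzylic and α to the ketone into the second carbonyl, while the chromene offers no allylic C–H bond (C2 is quaternary) as a competing site.

**Step 8**
Reactants: 10 1-(5,8-dimethoxy-2,2-dimethyl-2H-chromen-6-yl)-2-(4-methoxyphenyl)ethane-1,2-dione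
Product: 11 Dielsianone, 1-(5-hydroxy-8-methoxy-2,2-dimethyl-2H-chromen-6-yl)-2-(4-methoxyphenyl)ethane-1,2-dione
Conditions: BCl3 (1.5 equiv), CH2Cl2, −78 to −20 °C; then H2O
Reagents that add atoms: none
Why: Chelation-controlled Lewis-acid ether cleavage, in which BCl3 bridges the ring-bound carbonyl oxygen and the ortho (C5) methoxy oxygen in a six-membered chelate so that chloride removes only that methyl group, the non-chelated 8- and 4'-methoxy groups being left untouched at low temperature.

**Compound list**
1 | 2,5-dimethoxyphenol | Oc1cc(OC)ccc1OC | starting material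
2 | 2-(hydroxymethyl)-3,6-dimethoxyphenol | OCc1c(O)c(OC)ccc1OC | intermediate
3 | 2-hydroxy-3,6-dimethoxybenzaldehyde | O=Cc1c(O)c(OC)ccc1OC | intermediate
4 | 5-bromo-2-hydroxy-3,6-dimethoxybenzaldehyde | O=Cc1c(O)c(OC)cc(Br)c1OC | intermediate
5 | 5-bromo-3,6-dimethoxy-2-(propan-2-yloxy)benzaldehyde | O=Cc1c(OC(C)C)c(OC)cc(Br)c1OC | intermediate
6 | 1-bromo-3-ethynyl-2,5-dimethoxy-4-(propan-2-yloxy)benzene | C#Cc1c(OC(C)C)c(OC)cc(Br)c1OC | intermediate
7 | 6-bromo-5,8-dimethoxy-2,2-dimethyl-2H-chromene | COc1cc(Br)c(OC)c2C=CC(C)(C)Oc12 | intermediate
8 | 1-(4-methoxyphenyl)ethan-1-one (4'-methoxyacetophenone) | COc1ccc(cc1)C(C)=O | starting material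
9 | 2-(5,8-dimethoxy-2,2-dimethyl-2H-chromen-6-yl)-1-(4-methoxyphenyl)ethan-1-one | COc1ccc(cc1)C(=O)Cc1cc(OC)c2OC(C)(C)C=Cc2c1OC | intermediate
10 | 1-(5,8-dimethoxy-2,2-dimethyl-2H-chromen-6-yl)-2-(4-methoxyphenyl)ethane-1,2-dione | COc1ccc(cc1)C(=O)C(=O)c1cc(OC)c2OC(C)(C)C=Cc2c1OC | intermediate
11 | Dielsianone, 1-(5-hydroxy-8-methoxy-2,2-dimethyl-2H-chromen-6-yl)-2-(4-methoxyphenyl)ethane-1,2-dione | COc1ccc(C(=O)C(=O)c2cc(OC)c3c(c2O)C=CC(C)(C)O3)cc1 | target

**Step count and risks**
Total step count: 8. Longest linear sequence: 8 steps, from 1 to 11; compound 8 is bought.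

Steps most likely to fail:

1. Step 5 (proposed new method). Hydride transfer from a donor whose oxygen sits on an arene may be slower than 5-endo attack of the isopropoxy oxygen on the platinum-activated alkyne followed by loss of propene. It may also lose out to hydration or oligomerisation of the terminal alkyne. The fallback uses known chemistry and sets out from 4. Addition of 2-methylprop-1-enylmagnesium bromide (2.5 equiv, THF, 0 °C) to the aldehyde should give the allylic benzylic alcohol 4-bromo-2-(1-hydroxy-3-methylbut-2-en-1-yl)-3,6-dimethoxyphenol F1. Warming F1 with catalytic PPTS in toluene should dehydrate it to the ortho-quinone methide 4-bromo-3,6-dimethoxy-2-(3-methylbut-2-en-1-ylidene)cyclohexa-3,5-dien-1-one F2 (not isolated). Oxa-6π electrocyclisation of F2 closes the pyran ring at O1–C2 and comes back to the route at 7, so steps 3 to 5 are skipped and the C–H functionalisation is given up.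

2. Step 8. Protonation or chloride addition at the acid-sensitive C3=C4 bond of the chromene may compete, and ether cleavage may become unselective because the 1,2-dione offers BCl3 a second chelation site. The fallback sets out from 7 and moves the ether cleavage ahead of dione formation. Bromine–lithium exchange (n-BuLi, THF, −78 °C) should give (5,8-dimethoxy-2,2-dimethyl-2H-chromen-6-yl)lithium F3 (not isolated). Acylation of F3 with N-methoxy-N-methyl-2-(4-methoxyphenyl)acetamide should give the regioisomeric deoxybenzoin 1-(5,8-dimethoxy-2,2-dimethyl-2H-chromen-6-yl)-2-(4-methoxyphenyl)ethan-1-one F4. Its single, ring-bound carbonyl allows the C5 methyl ether to be removed under neutral conditions by iodide within a magnesium chelate (MgI2 etherate, toluene, 60 °C), giving 1-(5-hydroxy-8-methoxy-2,2-dimethyl-2H-chromen-6-yl)-2-(4-methoxyphenyl)ethan-1-one F5. Riley oxidation of F5 (SeO2, wet dioxane) then comes back to the route at 11, so the ether cleavage never meets the dione.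

3. Step 7. The selenium reagent may attack the electron-rich chromene alkene and arene, or over-oxidise, instead of cleanly oxidising the methylene. The fallback sets out from 9 and replaces the one-step oxidation by enolate oxygenation followed by alcohol oxidation. Enolate formation (KN(SiMe3)2, THF, −78 °C) and hydroxylation with 2-(phenylsulfonyl)-3-phenyloxaziridine should give the benzoin 2-(5,8-dimethoxy-2,2-dimethyl-2H-chromen-6-yl)-2-hydroxy-1-(4-methoxyphenyl)ethan-1-one F6 (racemic). Dess–Martin periodinane should oxidise F6 to the dione, coming back to the route at 10.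

**Further compounds**
F1 | step 5 | 4-bromo-2-(1-hydroxy-3-methylbut-2-en-1-yl)-3,6-dimethoxyphenol (racemic) | CC(C)=CC(O)c1c(O)c(OC)cc(Br)c1OC
F2 | step 5 | 4-bromo-3,6-dimethoxy-2-(3-methylbut-2-en-1-ylidene)cyclohexa-3,5-dien-1-one (alkene geometry not defined) | O=C1C(=CC=C(C)C)C(OC)=C(Br)C=C1OC
F3 | step 8 | (5,8-dimethoxy-2,2-dimethyl-2H-chromen-6-yl)lithium | [Li]c1cc(OC)c2OC(C)(C)C=Cc2c1OC
F4 | step 8 | 1-(5,8-dimethoxy-2,2-dimethyl-2H-chromen-6-yl)-2-(4-methoxyphenyl)ethan-1-one | COc1ccc(CC(=O)c2cc(OC)c3OC(C)(C)C=Cc3c2OC)cc1
F5 | step 8 | 1-(5-hydroxy-8-methoxy-2,2-dimethyl-2H-chromen-6-yl)-2-(4-methoxyphenyl)ethan-1-one | COc1ccc(CC(=O)c2cc(OC)c3OC(C)(C)C=Cc3c2O)cc1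
F6 | step 7 | 2-(5,8-dimethoxy-2,2-dimethyl-2H-chromen-6-yl)-2-hydroxy-1-(4-methoxyphenyl)ethan-1-one (racemic) | COc1ccc(cc1)C(=O)C(O)c1cc(OC)c2OC(C)(C)C=Cc2c1OC
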